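**Retrosynthetic overview**
- The target comes from a one-pot removal of five benzyl ethers and one PMB ester; the cinnamate C–C bond comes from a Heck coupling of a 4-bromo-2,3-dihydrobenzofuran with the acrylate of protected (R)-danshensu.
- The dihydrobenzofuran (last ring formed) comes from oxidative ring contraction (1,2-aryl shift) of a (2S)-5-bromoflavanone, which gives the C3 methyl ester and the 2,3-trans relationship directly.
- The flavanone pyranone ring (first ring formed) comes from an enantioselective 6-endo oxa-Michael cyclisation of a 2'-hydroxychalcone; the chalcone comes from an ortho-lithiated bromocatechol dibenzyl ether and a Weinreb cinnamamide.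
- The danshensu acrylate comes from copper-catalysed aryl Grignard opening of an (R)-glycidic ester, trapped with acryloyl chloride.
- All three arenes come from one building block, 1,2-bis(benzyloxy)-4-bromobenzene, made from catechol.

Assumption: potassium (2R)-oxirane-2-carboxylate and N-methoxy-N-methylacrylamide are taken as commercial, and the catalyst antipode that gives (2S) in step 6 is chosen from the two available.

**Step 1**
Reactants: 1 catechol
Product: 2 4-bromocatechol
Conditions: NBS (1.0 equiv), HBF4·OEt2 (10 mol%), MeCN, −30 °C → rt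
Reagents that add atoms: N-bromosuccinimide, O=C1CCC(=O)N1Br
Why: Electrophilic aromatic bromination (SEAr); the position para to one OH is the most activated unhindered site, and one equivalent of NBS at low temperature stops at the monobromide.

**Step 2**
Reactants: 2 4-bromocatechol
Product: 3 1,2-bis(benzyloxy)-4-bromobenzene
Conditions: BnBr (2.2 equiv), K2CO3, DMF, 60 °C, N2
Reagents that add atoms: benzyl bromide, BrCc1ccccc1
Why: Double Williamson ether synthesis (SN2 of the phenoxides on benzyl bromide) under mild carbonate base.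

**Step 3**
Reactants: 3 1,2-bis(benzyloxy)-4-bromobenzene; 4 N-methoxy-N-methylacrylamide
Product: 5 (E)-3-[3,4-bis(benzyloxy)phenyl]-N-methoxy-N-methylprop-2-enamide
Conditions: Pd(OAc)2 (2 mol%), P(o-tol)3 (6 mol%), Et3N, DMF, 100 °C
Reagents that add atoms: none
Why: Mizoroki–Heck reaction; the electron-poor acrylamide inserts regioselectively and β-hydride elimination gives the (E)-cinnamamide.

**Step 4**
Reactants: 3 1,2-bis(benzyloxy)-4-bromobenzene; 5 (E)-3-[3,4-bis(benzyloxy)phenyl]-N-methoxy-N-methylprop-2-enamide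
Product: 7 (E)-1-[2,3-bis(benzyloxy)-6-bromophenyl]-3-[3,4-bis(benzyloxy)phenyl]prop-2-en-1-one, via aryllithium 6 (not isolated)
Conditions: LDA (1.05 equiv), THF, −78 °C, 1 h; then 5 (0.9 equiv), −78 °C, 2 h; 1 M HCl quench at −78 °C
Reagents that add atoms: none
Why: Directed ortho-metalation followed by Weinreb ketone synthesis; LDA removes the proton flanked by OBn and Br (the most acidic one), the aryllithium is held at −78 °C to avoid aryne formation, and the chelated tetrahedral adduct of 1,2-addition collapses to the enone only on quench.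

**Step 5**
Reactants: 7 (E)-1-[2,3-bis(benzyloxy)-6-bromophenyl]-3-[3,4-bis(benzyloxy)phenyl]prop-2-en-1-one
Product: 8 (E)-1-[3-(benzyloxy)-6-bromo-2-hydroxyphenyl]-3-[3,4-bis(benzyloxy)phenyl]prop-2-en-1-one
Conditions: BCl3 (1.05 equiv), CH2Cl2, −78 °C, 30 min; MeOH then aq. NaHCO3
Reagents that add atoms: none
Why: Chelation-controlled Lewis-acid dealkylation; BCl3 binds the ketone and cleaves only the benzyl ether ortho to it through a six-membered chelate, leaving the other four benzyl ethers.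

**Step 6**
Reactants: 8 (E)-1-[3-(benzyloxy)-6-bromo-2-hydroxyphenyl]-3-[3,4-bis(benzyloxy)phenyl]prop-2-en-1-one
Product: 9 (2S)-8-(benzyloxy)-2-[3,4-bis(benzyloxy)phenyl]-5-bromo-2,3-dihydro-4H-chromen-4-one
Conditions: tert-leucine-derived iminophosphorane–thiourea catalyst [(4-MeOC6H4)3P=N–CH2–CH(t-Bu)–NH–C(S)–NH–C6H3-3,5-(CF3)2] (10 mol%), toluene, −20 °C, 48 h; AcOH quench
Reagents that add atoms: none
Why: Proposed new method: a chiral bifunctional iminophosphorane–thiourea superbase deprotonates the chelated 2'-OH to a tight chiral ion pair while the thiourea binds the enone carbonyl, so the phenoxide adds 6-endo-trig to one face of the (E)-enone and the iminophosphonium protonates the enolate, setting C2 as (S) under kinetic control (the AcOH quench stops retro-oxa-Michael erosion); the closest known reaction type is the cinchona/thiourea-catalysed oxa-Michael cyclisation of α-ester-activated 2'-hydroxychalcones and iminophosphorane-catalysed oxa-Michael additions of alcohols to unsaturated esters.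

**Step 7**
Reactants: 9 (2S)-8-(benzyloxy)-2-[3,4-bis(benzyloxy)phenyl]-5-bromo-2,3-dihydro-4H-chromen-4-one
Product: 11 methyl (2S,3S)-7-(benzyloxy)-2-[3,4-bis(benzyloxy)phenyl]-4-bromo-2,3-dihydro-1-benzofuran-3-carboxylate, via enol ether 10 (not isolated)
Conditions: HC(OMe)3, conc. H2SO4 (0.5 equiv), rt, 1 h; then PhI(OAc)2 (1.2 equiv), rt, 12 h; aq. NaHCO3
Reagents that add atoms: trimethyl orthoformate, COC(OC)OC
Why: Hypervalent-iodine oxidative ring contraction of a flavanone (1,2-aryl shift): the iodane adds to C3 of enol ether 10 anti to the C2 aryl, methanol ketalises C4, and the A-ring carbon C4a migrates from C4 to C3 antiperiplanar to the departing PhI (inversion at C3), which gives the 2,3-trans methyl ester (3S) while the (2S) centre is not touched.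

**Step 8**
Reactants: 12 potassium (2R)-oxirane-2-carboxylate
Product: 13 4-methoxybenzyl (2R)-oxirane-2-carboxylate
Conditions: PMBCl (1.1 equiv), Bu4NI (5 mol%), DMF, rt → 40 °C
Reagents that add atoms: 4-methoxybenzyl chloride, COc1ccc(CCl)cc1
Why: SN2 O-alkylation of the carboxylate salt (iodide-catalysed), which does not touch the epoxide stereocentre.

**Step 9**
Reactants: 3 1,2-bis(benzyloxy)-4-bromobenzene; 13 4-methoxybenzyl (2R)-oxirane-2-carboxylate; 14 acryloyl chloride
Product: 17 4-methoxybenzyl (2R)-2-(acryloyloxy)-3-[3,4-bis(benzyloxy)phenyl]propanoate, via arylmagnesium bromide 15 (not isolated), via magnesium alkoxide 16 (not isolated)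
Conditions: Mg, THF, 50 °C (Grignard, 0.95 equiv vs 13); CuI (10 mol%), 13, −40 → −20 °C; then acryloyl chloride (1.3 equiv), −20 → 0 °C
Reagents that add atoms: none
Why: Copper-catalysed SN2 ring opening of the glycidic ester by the aryl Grignard reagent at the terminal carbon C3 (the C2–O bond is not broken, so the (R) centre is kept), then O-acylation of the magnesium alkoxide in the same flask.

**Step 10**
Reactants: 11 methyl (2S,3S)-7-(benzyloxy)-2-[3,4-bis(benzyloxy)phenyl]-4-bromo-2,3-dihydro-1-benzofuran-3-carboxylate; 17 4-methoxybenzyl (2R)-2-(acryloyloxy)-3-[3,4-bis(benzyloxy)phenyl]propanoate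
Product: 18 methyl (2S,3S)-7-(benzyloxy)-2-[3,4-bis(benzyloxy)phenyl]-4-[(E)-3-{[(2R)-3-[3,4-bis(benzyloxy)phenyl]-1-[(4-methoxybenzyl)oxy]-1-oxopropan-2-yl]oxy}-3-oxoprop-1-en-1-yl]-2,3-dihydro-1-benzofuran-3-carboxylate
Conditions: Pd2(dba)3 (2.5 mol%), P(t-Bu)3·HBF4 (10 mol%), Cy2NMe (1.5 equiv), 1,4-dioxane, 70 °C
Reagents that add atoms: none
Why: Mizoroki–Heck reaction with the bulky electron-rich P(t-Bu)3 ligand, which allows oxidative addition of the hindered electron-rich aryl bromide at 70 °C and gives the (E)-cinnamate, while the hindered amine base is too weak to epimerise C3 or open the ring.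

**Step 11**
Reactants: 18 the fully protected ester from step 10
Product: 19 monomethyl lithospermate
Conditions: BCl3 (12 equiv), pentamethylbenzene (18 equiv), CH2Cl2, −78 → −40 °C; aq. citric acid/THF quench; reverse-phase HPLC
Reagents that add atoms: none
Why: Lewis-acid debenzylation with a non-Lewis-basic cation scavenger; the benzyl and PMB cations are taken up by Friedel–Crafts alkylation of pentamethylbenzene at low temperature, so the alkene, the methyl ester, the cinnamate ester and the three stereocentres are untouched.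

**Compound list**
1 | catechol | Oc1ccccc1O | starting material
2 | 4-bromocatechol | Oc1ccc(Br)cc1O | intermediate
3 | 1,2-bis(benzyloxy)-4-bromobenzene | Brc1ccc(OCc2ccccc2)c(OCc2ccccc2)c1 | intermediate
4 | N-methoxy-N-methylacrylamide | C=CC(=O)N(C)OC | starting material
5 | (E)-3-[3,4-bis(benzyloxy)phenyl]-N-methoxy-N-methylprop-2-enamide | CON(C)C(=O)/C=C/c1ccc(OCc2ccccc2)c(OCc2ccccc2)c1 | intermediate
6 | [2,3-bis(benzyloxy)-6-bromophenyl]lithium | [Li]c1c(Br)ccc(OCc2ccccc2)c1OCc1ccccc1 | intermediate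
7 | (E)-1-[2,3-bis(benzyloxy)-6-bromophenyl]-3-[3,4-bis(benzyloxy)phenyl]prop-2-en-1-one | O=C(/C=C/c1ccc(OCc2ccccc2)c(OCc2ccccc2)c1)c1c(Br)ccc(OCc2ccccc2)c1OCc1ccccc1 | intermediate
8 | (E)-1-[3-(benzyloxy)-6-bromo-2-hydroxyphenyl]-3-[3,4-bis(benzyloxy)phenyl]prop-2-en-1-one | O=C(/C=C/c1ccc(OCc2ccccc2)c(OCc2ccccc2)c1)c1c(Br)ccc(OCc2ccccc2)c1O | intermediate
9 | (2S)-8-(benzyloxy)-2-[3,4-bis(benzyloxy)phenyl]-5-bromo-2,3-dihydro-4H-chromen-4-one | O=C1C[C@@H](c2ccc(OCc3ccccc3)c(OCc3ccccc3)c2)Oc2c(OCc3ccccc3)ccc(Br)c21 | intermediate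
10 | (2S)-8-(benzyloxy)-2-[3,4-bis(benzyloxy)phenyl]-5-bromo-4-methoxy-2H-chromene | COC1=C[C@@H](c2ccc(OCc3ccccc3)c(OCc3ccccc3)c2)Oc2c(OCc3ccccc3)ccc(Br)c21 | intermediate
11 | methyl (2S,3S)-7-(benzyloxy)-2-[3,4-bis(benzyloxy)phenyl]-4-bromo-2,3-dihydro-1-benzofuran-3-carboxylate (2,3-trans) | COC(=O)[C@H]1c2c(Br)ccc(OCc3ccccc3)c2O[C@@H]1c1ccc(OCc2ccccc2)c(OCc2ccccc2)c1 | intermediate
12 | potassium (2R)-oxirane-2-carboxylate | [K+].[O-]C(=O)[C@H]1CO1 | starting material
13 | 4-methoxybenzyl (2R)-oxirane-2-carboxylate | COc1ccc(COC(=O)[C@H]2CO2)cc1 | intermediate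
14 | acryloyl chloride | C=CC(=O)Cl | starting material
15 | [3,4-bis(benzyloxy)phenyl]magnesium bromide | Br[Mg]c1ccc(OCc2ccccc2)c(OCc2ccccc2)c1 | intermediate
16 | bromomagnesium alkoxide of 4-methoxybenzyl (2R)-3-[3,4-bis(benzyloxy)phenyl]-2-hydroxypropanoate | COc1ccc(COC(=O)[C@@H](Cc2ccc(OCc3ccccc3)c(OCc3ccccc3)c2)O[Mg]Br)cc1 | intermediate
17 | 4-methoxybenzyl (2R)-2-(acryloyloxy)-3-[3,4-bis(benzyloxy)phenyl]propanoate | C=CC(=O)O[C@H](Cc1ccc(OCc2ccccc2)c(OCc2ccccc2)c1)C(=O)OCc1ccc(OC)cc1 | intermediate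
18 | penta-O-benzyl monomethyl lithospermate 4-methoxybenzyl ester (2S,3S,2'R; E) | COC(=O)[C@H]1c2c(/C=C/C(=O)O[C@H](Cc3ccc(OCc4ccccc4)c(OCc4ccccc4)c3)C(=O)OCc3ccc(OC)cc3)ccc(OCc3ccccc3)c2O[C@@H]1c1ccc(OCc2ccccc2)c(OCc2ccccc2)c1 | intermediate
19 | monomethyl lithospermate | COC(=O)[C@H]1c2c(/C=C/C(=O)O[C@H](Cc3ccc(O)c(O)c3)C(=O)O)ccc(O)c2O[C@@H]1c1ccc(O)c(O)c1 | target

**Totals**
Total step count: 11.
Longest linear sequence: 9 steps (steps 1, 2, 3, 4, 5, 6, 7, 10, 11).

**Steps most likely to fail**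

Step 4 (hindered ortho-bromoaryllithium with an unsaturated Weinreb amide; risks are aryne formation, slow acylation and conjugate addition). The fallback sets out from 5 and 3 and comes back at 7. Weinreb amide 5 is reduced with DIBAL-H (THF, −78 °C) to (E)-3-[3,4-bis(benzyloxy)phenyl]prop-2-enal F1. Aryllithium 6, made from 3 as before, adds to this aldehyde within minutes at −78 °C, much faster than to an amide, to give racemic (E)-1-[2,3-bis(benzyloxy)-6-bromophenyl]-3-[3,4-bis(benzyloxy)phenyl]prop-2-en-1-ol F2. Oxidation of the allylic alcohol with MnO2 (CH2Cl2, rt) gives chalcone 7.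

Step 6 (the proposed new catalytic asymmetric cyclisation; risks are low ee and racemisation by retro-oxa-Michael). The fallback uses known chemistry, sets out from 8 and comes back at 9. Chalcone 8 is cyclised without stereocontrol (NaOAc, EtOH, reflux) to racemic 8-(benzyloxy)-2-[3,4-bis(benzyloxy)phenyl]-5-bromo-2,3-dihydro-4H-chromen-4-one F3. A kinetic resolution by asymmetric transfer hydrogenation (Cp*RhCl(TsDPEN), HCO2H/Et3N, EtOAc, rt; the catalyst antipode that consumes the (2R)-ketone) reduces the unwanted enantiomer to (2R,4R)-8-(benzyloxy)-2-[3,4-bis(benzyloxy)phenyl]-5-bromo-3,4-dihydro-2H-chromen-4-ol F4 (2,4-cis). The unreacted (2S)-flavanone 9 is separated by chromatography (maximum 50%).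

Step 7 (the ring contraction; risks are competing 2,3-shift of the electron-rich B-ring to an isoflavone, dehydrogenation to the flavone, and oxidation of the benzyloxyarenes by iodine(III)). The fallback sets out from 9 and comes back at 11 by a Wolff ring contraction, which has no cationic C3.
- LiHMDS and CF3CO2CH2CF3 (THF, −78 °C) give (2S)-8-(benzyloxy)-2-[3,4-bis(benzyloxy)phenyl]-5-bromo-3-(trifluoroacetyl)-2,3-dihydro-4H-chromen-4-one F5.
- Detrifluoroacetylative diazo transfer (MsN3, Et3N, MeCN) gives 8-(benzyloxy)-2-[3,4-bis(benzyloxy)phenyl]-5-bromo-3-diazo-2,3-dihydro-4H-chromen-4-one F6 (C2 as in 9).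
- Irradiation at 365 nm in MeOH/THF causes the 1,2-shift of the aryl carbon to the carbene carbon and gives the ketene [7-(benzyloxy)-2-[3,4-bis(benzyloxy)phenyl]-4-bromo-1-benzofuran-3(2H)-ylidene]methanone F7.
- Methanol adds to the ketene and protonation anti to the C2 aryl gives mainly methyl (2S,3R)-7-(benzyloxy)-2-[3,4-bis(benzyloxy)phenyl]-4-bromo-2,3-dihydro-1-benzofuran-3-carboxylate F8 (2,3-cis).
- Catalytic NaOMe in MeOH (0 °C → rt) epimerises C3 to the more stable trans ester 11.

**Further compounds**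
F1 | step 4 | (E)-3-[3,4-bis(benzyloxy)phenyl]prop-2-enal | O=C/C=C/c1ccc(OCc2ccccc2)c(OCc2ccccc2)c1
F2 | step 4 | racemic (E)-1-[2,3-bis(benzyloxy)-6-bromophenyl]-3-[3,4-bis(benzyloxy)phenyl]prop-2-en-1-ol | OC(/C=C/c1ccc(OCc2ccccc2)c(OCc2ccccc2)c1)c1c(Br)ccc(OCc2ccccc2)c1OCc1ccccc1
F3 | step 6 | racemic 8-(benzyloxy)-2-[3,4-bis(benzyloxy)phenyl]-5-bromo-2,3-dihydro-4H-chromen-4-one | O=C1CC(c2ccc(OCc3ccccc3)c(OCc3ccccc3)c2)Oc2c(OCc3ccccc3)ccc(Br)c21
F4 | step 6 | (2R,4R)-8-(benzyloxy)-2-[3,4-bis(benzyloxy)phenyl]-5-bromo-3,4-dihydro-2H-chromen-4-ol (2,4-cis) | O[C@@H]1C[C@H](c2ccc(OCc3ccccc3)c(OCc3ccccc3)c2)Oc2c(OCc3ccccc3)ccc(Br)c21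
F5 | step 7 | (2S)-8-(benzyloxy)-2-[3,4-bis(benzyloxy)phenyl]-5-bromo-3-(trifluoroacetyl)-2,3-dihydro-4H-chromen-4-one (C3 epimers/enol) | O=C1C(C(=O)C(F)(F)F)[C@@H](c2ccc(OCc3ccccc3)c(OCc3ccccc3)c2)Oc2c(OCc3ccccc3)ccc(Br)c21
F6 | step 7 | 8-(benzyloxy)-2-[3,4-bis(benzyloxy)phenyl]-5-bromo-3-diazo-2,3-dihydro-4H-chromen-4-one (C2 as in 9) | O=C1C(=[N+]=[N-])[C@@H](c2ccc(OCc3ccccc3)c(OCc3ccccc3)c2)Oc2c(OCc3ccccc3)ccc(Br)c21
F7 | step 7 | [7-(benzyloxy)-2-[3,4-bis(benzyloxy)phenyl]-4-bromo-1-benzofuran-3(2H)-ylidene]methanone (ketene; C2 as in 9) | O=C=C1c2c(Br)ccc(OCc3ccccc3)c2O[C@@H]1c1ccc(OCc2ccccc2)c(OCc2ccccc2)c1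
F8 | step 7 | methyl (2S,3R)-7-(benzyloxy)-2-[3,4-bis(benzyloxy)phenyl]-4-bromo-2,3-dihydro-1-benzofuran-3-carboxylate (2,3-cis) | COC(=O)[C@@H]1c2c(Br)ccc(OCc3ccccc3)c2O[C@@H]1c1ccc(OCc2ccccc2)c(OCc2ccccc2)c1
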